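The target is cut at both butenolides. Each spiro carbon (C5 of a 2(5H)-furanone and a cyclobutane carbon at once) bears the ring oxygen O1 and the vinylic C4, the imprint of a C(=O)–C=C unit joined across a ketone C=O. The two spiro carbons are neighbours, so they map onto a cyclobutane-1,2-dione. One phosphine-catalysed operation lets two antipodal 2-(1-acetoxybutyl)cyclopropenones open and add in turn across both carbonyls of a tartrate-derived, C2-symmetric trans-3,4-bis(silyloxy)cyclobutane-1,2-dione. It forms both C4–C5 bonds, both lactone C–O bonds and both spiro centres. The four bromines follow: the ring pair by double inversion, the vinylic pair last.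

Key step: step 9

Locants: 1,7-dioxadispiro[4.0.4.2]dodecane numbering is used. Butenolide A is O1, C2(=O), C3, C4, C5 (spiro); butenolide B is C6 (spiro), O7, C8(=O), C9, C10; C11 (next to C6) and C12 (next to C5) complete the cyclobutane.

Assumption: the lipase acylates the (S)-alcohol of 6 (propyl in the large pocket, ethynyl in the medium one); if the opposite sense holds, step 5 delivers the (R)-acetate and step 6 the (S)-acetate, and both antipodes are still obtained.

Remark on the resolution: each antipode of 6 is taken from a run of its own, the (S)-acetate from an acetylation held below half conversion (step 5) and the (R)-alcohol from a hemisuccinylation driven past half conversion (step 6). A kinetic resolution gives the acylated product and the unreacted partner at their best purity on opposite sides of half conversion. The unreacted, (R)-enriched alcohol left by step 5 can be added to the charge of step 6.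

Remark on the design: the ring bromides are installed before the vinylic ones, because bromide must enter each ring carbon past C4 or C10 of the neighbouring butenolide and that path is open only while these carry hydrogen.

Step 1
Reactants: 1 diethyl L-tartrate
Product: 2 diethyl (2R,3R)-2,3-bis(tert-butyldimethylsilyloxy)butanedioate
Conditions: TBSCl (2.6 equiv), imidazole (5 equiv), DMAP (cat.), DMF, 40 °C
Reagents that add atoms: tert-butyldimethylsilyl chloride, CC(C)(C)[Si](C)(C)Cl
Why: Imidazole-mediated O-silylation of both secondary hydroxyls breaks no bond at a stereocentre and gives bulky ethers that later shield one face of each ketone and cannot leave as nucleofuges.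

Step 2
Reactants: 2 diethyl (2R,3R)-2,3-bis(tert-butyldimethylsilyloxy)butanedioate
Product: 3 (2R,3R)-2,3-bis(tert-butyldimethylsilyloxy)butanedial
Conditions: i-Bu2AlH (2.2 equiv), toluene, −78 °C; MeOH, then aq. potassium sodium tartrate; used crude
Reagents that add atoms: none
Why: Half-reduction of an α-oxygenated ester stops at the tetrahedral aluminium hemiacetal at −78 °C and releases the aldehyde only on work-up, so no over-reduction and no epimerisation of the α-silyloxy centres is expected.

Step 3
Reactants: 3 (2R,3R)-2,3-bis(tert-butyldimethylsilyloxy)butanedial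
Product: 4 (1S,2R,3S,4S)-3,4-bis(tert-butyldimethylsilyloxy)cyclobutane-1,2-diol
Conditions: 3 added over 4 h to SmI2 (3 equiv, 0.05 M), THF, −78 °C → rt; aq. NH4Cl
Reagents that add atoms: none
Why: Intramolecular SmI2 pinacol coupling of a 1,4-dicarbonyl closes the cyclobutane through a samarium-bridged diketyl (hence the cis diol), slow inverse addition favouring ring closure over oligomerisation; the two new carbinol centres need no control because both are oxidised next, and the silyloxy centres are untouched (their descriptors change only through CIP priorities).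

Step 4
Reactants: 4 (1S,2R,3S,4S)-3,4-bis(tert-butyldimethylsilyloxy)cyclobutane-1,2-diol
Product: 5 (3R,4R)-3,4-bis(tert-butyldimethylsilyloxy)cyclobutane-1,2-dione
Conditions: (COCl)2, DMSO, CH2Cl2, −78 °C; Et3N, −78 → −30 °C; cold pentane, rapid cold pH 7 wash; used at once
Reagents that add atoms: none
Why: Swern oxidation takes a vicinal diol to the 1,2-dione without C–C cleavage, and below −30 °C the amine should not enolise the α-silyloxy ketones, so the trans (3R,4R) centres survive.

Step 5
Reactants: 6 rac-hex-1-yn-3-ol
Product: 7 (S)-hex-1-yn-3-yl acetate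
Conditions: vinyl acetate (3 equiv), Novozym 435 (immobilised Candida antarctica lipase B), hexane, 30 °C, stopped below 50 % conversion; filtration; chromatography
Reagents that add atoms: vinyl acetate, CC(=O)OC=C
Why: Lipase-catalysed kinetic resolution by irreversible transesterification acylates only the faster antipode, selected through the size difference between propyl and ethynyl, and stopping short of half conversion keeps the (S)-acetate enantiomerically clean, the stereocentre being selected and not created.

Step 6
Reactants: 6 rac-hex-1-yn-3-ol
Product: 9 (R)-hex-1-yn-3-yl acetate, via (R)-hex-1-yn-3-ol 8 (not isolated)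
Conditions: succinic anhydride (0.7 equiv), Novozym 435, t-BuOMe, 30 °C, run past 50 % conversion; filtration; aq. Na2CO3 wash; dried organic phase, then Ac2O, pyridine, DMAP (cat.), 0 °C → rt
Reagents that add atoms: acetic anhydride, CC(=O)OC(C)=O
Why: Lipase-catalysed kinetic resolution with a cyclic anhydride turns the fast (S)-alcohol into an acidic hemisuccinate that the base wash removes, overshooting half conversion leaves the slow (R)-alcohol enantiomerically clean in the organic phase, and DMAP-catalysed O-acetylation of that solution leaves the carbinol C–O bond intact, so the (R) configuration is retained.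

Step 7
Reactants: 7 (S)-hex-1-yn-3-yl acetate; 10 (trifluoromethyl)trimethylsilane
Product: 12 2-[(1S)-1-acetoxybutyl]cycloprop-2-en-1-one, via (S)-gem-difluorocyclopropene 11 (not isolated)
Conditions: TMSCF3 (2.5 equiv), NaI (2.2 equiv), THF, 65 °C, sealed tube; then wet silica gel, CH2Cl2, rt
Reagents that add atoms: (trifluoromethyl)trimethylsilane 10, C[Si](C)(C)C(F)(F)F; water, O
Why: Iodide-triggered release of difluorocarbene from 10 and its [2+1] addition to the terminal alkyne give the 3,3-difluorocyclopropene, which ionises to the cyclopropenylium ion on moist silica and hydrolyses to the cyclopropenone without touching the acetoxy stereocentre.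

Step 8
Reactants: 9 (R)-hex-1-yn-3-yl acetate; 10 (trifluoromethyl)trimethylsilane
Product: 14 2-[(1R)-1-acetoxybutyl]cycloprop-2-en-1-one, via (R)-gem-difluorocyclopropene 13 (not isolated)
Conditions: TMSCF3 (2.5 equiv), NaI (2.2 equiv), THF, 65 °C, sealed tube; then wet silica gel, CH2Cl2, rt
Reagents that add atoms: (trifluoromethyl)trimethylsilane 10, C[Si](C)(C)C(F)(F)F; water, O
Why: The same difluorocarbene [2+1] addition and hydrolysis as in step 7 are applied to the antipodal acetate, again without involving the stereocentre.

Step 9
Reactants: 5 (3R,4R)-3,4-bis(tert-butyldimethylsilyloxy)cyclobutane-1,2-dione; 12 2-[(1S)-1-acetoxybutyl]cycloprop-2-en-1-one; 14 2-[(1R)-1-acetoxybutyl]cycloprop-2-en-1-one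
Product: 16 dispiro bis(butenolide) bis(silyl ether), via mono-spiro ketone 15 (not isolated)
Conditions: 12 (1.0 equiv) added over 1 h to 5 and PMe3 (10 mol %), toluene, −40 °C; then 14 (1.2 equiv), PMe3 (10 mol %), −40 °C → rt
Reagents that add atoms: none
Why: PMe3 adds to the unsubstituted ring carbon of 12, the strained ring opens to a ketenyl phosphorus ylide, the ylide carbon attacks one carbonyl of 5, the alkoxide acylates itself on the ketene, and the β-phosphonio lactone enolate expels PMe3 to give 15; the same cycle with 14 on the remaining ketone gives 16. The closest known reaction type is the phosphine-catalysed (3+2) annulation of cyclopropenones with aldehydes and activated ketones (isatins, α-keto esters) to butenolides. Each butenolide ring closes by 5-exo-dig attack of the tertiary alkoxide oxygen on the ketene carbon (O1–C2 and O7–C8) after intermolecular formation of C4–C5 and C10–C6. The first spiro centre is set by approach of the ylide anti to the silyloxy group on the neighbouring ring carbon (substrate control from the tartrate-derived centre); the second is set by the same anti relationship to its own silyloxy neighbour, reinforced by approach past the small lactone oxygen of the first spiro ring, so that O1 and O7 end up trans and each is cis to its adjacent silyloxy group. The step needs chemoselectivity (mono- before bis-annulation, so that the two antipodes are installed in turn), secured by the higher electrophilicity of the 1,2-dione over the hindered ketone 15 and by slow addition of one equivalent of 12; because 5 is C2-symmetric, either carbonyl gives the same 15, and phosphine attack at the unsubstituted carbon places the side chain at C3 and hydrogen at C4. Neutral conditions, low catalyst loading and low temperature keep the acetates in place and limit phosphine addition to the dione.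

Step 10
Reactants: 16 dispiro bis(butenolide) bis(silyl ether)
Product: 17 dispiro bis(butenolide) trans-11,12-diol
Conditions: HF·pyridine, pyridine, THF, 0 °C → rt
Reagents that add atoms: none
Why: Fluoride-driven Si–O cleavage under buffered acidic conditions removes both secondary silyl groups while acetates, lactones and the carbinol C–O bonds stay intact, so all configurations are retained.

Step 11
Reactants: 17 dispiro bis(butenolide) trans-11,12-diol
Product: 18 dispiro bis(butenolide) 11,12-bis(triflate)
Conditions: Tf2O (3 equiv), pyridine (6 equiv), CH2Cl2, −30 → 0 °C; cold work-up, used directly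
Reagents that add atoms: trifluoromethanesulfonic anhydride, O=S(=O)(OS(=O)(=O)C(F)(F)F)C(F)(F)F
Why: O-sulfonylation with retention installs the strongest practical nucleofuge on the hindered cyclobutyl carbinols, and the trans arrangement leaves no hydrogen anti to either triflate, so elimination is not open.

Step 12
Reactants: 18 dispiro bis(butenolide) 11,12-bis(triflate)
Product: 19 dispiro bis(butenolide) trans-11,12-dibromide
Conditions: Bu4NBr (6 equiv), MeCN–toluene, rt → 50 °C
Reagents that add atoms: tetrabutylammonium bromide, CCCC[N+](CCCC)(CCCC)CCCC.[Br-]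
Why: Two SN2 displacements of secondary triflates by bromide, each with inversion, move each ring substituent from cis to trans relative to its neighbouring lactone oxygen and give the trans-dibromide of the target, ionisation being disfavoured by the flanking oxygenated spiro carbons and the weakly ionising medium.

Step 13
Reactants: 19 dispiro bis(butenolide) trans-11,12-dibromide
Product: 21 target CNP0266230.1, via bis(3,4-dibromolactone) 20 (not isolated)
Conditions: Br2 (2.5 equiv), CH2Cl2, 0 °C → rt, dark; evaporation; DBU (2.5 equiv), toluene, 0 °C → rt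
Reagents that add atoms: bromine, BrBr
Why: Ionic anti-addition of bromine to each trisubstituted butenolide alkene followed by base-induced dehydrobromination (bromination–dehydrobromination of an α-substituted α,β-unsaturated ester) should return the conjugated alkene with bromine at C4 and C10, because the only hydrogen whose loss with the tertiary α-bromide gives a conjugated product is the one geminal to the new bromine, held syn-periplanar to the C–Br bond in the five-membered ring; the cyclobutyl bromides have no anti hydrogen on the neighbouring CHBr and the side-chain centres are not touched.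

Compound list
1 | diethyl L-tartrate, diethyl (2R,3R)-2,3-dihydroxybutanedioate | CCOC(=O)[C@H](O)[C@@H](O)C(=O)OCC | starting material
2 | diethyl (2R,3R)-2,3-bis(tert-butyldimethylsilyloxy)butanedioate | CCOC(=O)[C@H](O[Si](C)(C)C(C)(C)C)[C@@H](O[Si](C)(C)C(C)(C)C)C(=O)OCC | intermediate
3 | (2R,3R)-2,3-bis(tert-butyldimethylsilyloxy)butanedial | O=C[C@H](O[Si](C)(C)C(C)(C)C)[C@@H](O[Si](C)(C)C(C)(C)C)C=O | intermediate
4 | (1S,2R,3S,4S)-3,4-bis(tert-butyldimethylsilyloxy)cyclobutane-1,2-diol (cis diol, silyloxy groups trans; any trans-diol isomer converges at 5) | O[C@@H]1[C@H](O[Si](C)(C)C(C)(C)C)[C@@H](O[Si](C)(C)C(C)(C)C)[C@@H]1O | intermediate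
5 | (3R,4R)-3,4-bis(tert-butyldimethylsilyloxy)cyclobutane-1,2-dione | O=C1[C@H](O[Si](C)(C)C(C)(C)C)[C@@H](O[Si](C)(C)C(C)(C)C)C1=O | intermediate
6 | rac-hex-1-yn-3-ol | CCCC(O)C#C | starting material
7 | (S)-hex-1-yn-3-yl acetate | CCC[C@H](OC(C)=O)C#C | intermediate
8 | (R)-hex-1-yn-3-ol (the slow-reacting antipode, carried in solution) | CCC[C@@H](O)C#C | intermediate
9 | (R)-hex-1-yn-3-yl acetate | CCC[C@@H](OC(C)=O)C#C | intermediate
10 | (trifluoromethyl)trimethylsilane | C[Si](C)(C)C(F)(F)F | starting material
11 | (1S)-1-(3,3-difluorocycloprop-1-en-1-yl)butyl acetate | CCC[C@H](OC(C)=O)C1=CC1(F)F | intermediate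
12 | 2-[(1S)-1-acetoxybutyl]cycloprop-2-en-1-one | CCC[C@H](OC(C)=O)C1=CC1=O | intermediate
13 | (1R)-1-(3,3-difluorocycloprop-1-en-1-yl)butyl acetate | CCC[C@@H](OC(C)=O)C1=CC1(F)F | intermediate
14 | 2-[(1R)-1-acetoxybutyl]cycloprop-2-en-1-one | CCC[C@@H](OC(C)=O)C1=CC1=O | intermediate
15 | mono-spiro ketone: 3-[(1S)-1-acetoxybutyl]-2(5H)-furanone whose C5 is a ring carbon of a trans-bis(tert-butyldimethylsilyloxy)cyclobutanone, the ketone being the future C6; lactone oxygen cis to the silyloxy group on the adjacent ring carbon | CCC[C@H](OC(C)=O)C1=C[C@@]2(OC1=O)[C@H](O[Si](C)(C)C(C)(C)C)[C@@H](O[Si](C)(C)C(C)(C)C)C2=O | intermediate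
16 | 3-[(1S)-1-acetoxybutyl]-9-[(1R)-1-acetoxybutyl]-11,12-bis(tert-butyldimethylsilyloxy)-1,7-dioxadispiro[4.0.4.2]dodeca-3,9-diene-2,8-dione; O1 and O7 trans across C5–C6, 12-silyloxy cis to O1, 11-silyloxy cis to O7 | CCC[C@H](OC(C)=O)C1=C[C@@]2(OC1=O)[C@H](O[Si](C)(C)C(C)(C)C)[C@@H](O[Si](C)(C)C(C)(C)C)[C@@]21OC(=O)C([C@@H](CCC)OC(C)=O)=C1 | intermediate
17 | the 11,12-diol of 16 (12-OH cis to O1, 11-OH cis to O7, hydroxyls trans) | CCC[C@H](OC(C)=O)C1=C[C@@]2(OC1=O)[C@H](O)[C@@H](O)[C@@]21OC(=O)C([C@@H](CCC)OC(C)=O)=C1 | intermediate
18 | the 11,12-bis(trifluoromethanesulfonate) of 17, configuration unchanged | CCC[C@H](OC(C)=O)C1=C[C@@]2(OC1=O)[C@H](OS(=O)(=O)C(F)(F)F)[C@@H](OS(=O)(=O)C(F)(F)F)[C@@]21OC(=O)C([C@@H](CCC)OC(C)=O)=C1 | intermediate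
19 | 3-[(1S)-1-acetoxybutyl]-9-[(1R)-1-acetoxybutyl]-11,12-dibromo-1,7-dioxadispiro[4.0.4.2]dodeca-3,9-diene-2,8-dione; 12-Br trans to O1 and cis to C4, 11-Br trans to O7 and cis to C10, ring bromines trans | CCC[C@H](OC(C)=O)C1=C[C@@]2(OC1=O)[C@@H](Br)[C@H](Br)[C@@]21OC(=O)C([C@@H](CCC)OC(C)=O)=C1 | intermediate
20 | 3,4,9,10,11,12-hexabromo adduct of 19 (3,4-trans and 9,10-trans dibromolactones; the four new centres are not assigned and are lost in the elimination) | CCC[C@H](OC(C)=O)C1(Br)C(Br)[C@@]2(OC1=O)[C@@H](Br)[C@H](Br)[C@@]21OC(=O)C(Br)([C@@H](CCC)OC(C)=O)C1Br | intermediate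
21 | CNP0266230.1: 3-[(1S)-1-acetoxybutyl]-9-[(1R)-1-acetoxybutyl]-4,10,11,12-tetrabromo-1,7-dioxadispiro[4.0.4.2]dodeca-3,9-diene-2,8-dione, ring configuration as in 19 | CCC[C@H](OC(C)=O)C1=C(Br)[C@@]2(OC1=O)[C@@H](Br)[C@H](Br)[C@@]21OC(=O)C([C@@H](CCC)OC(C)=O)=C1Br | target

Total step count: 13. Longest linear sequence: 9 steps (steps 1, 2, 3, 4, 9, 10, 11, 12, 13).

Steps most likely to fail

Step 9. The trialkylphosphine may be captured reversibly by the very electrophilic 1,2-dione instead of the cyclopropenone. The dione may enolise or ring-contract under the zwitterionic intermediates. Mono- and bis-annulation may not separate cleanly, which would scramble the two side-chain antipodes. The phosphine may also trigger loss of acetate from the product butenolide. The fallback never exposes a 1,2-dione to the phosphine and brings the two ketones on stage one at a time. It sets out from diol 4. Silylation with one equivalent of TESCl and imidazole should fall on the hydroxyl that is trans to its silyloxy neighbour and give the mono(triethylsilyl) ether F1. Dess–Martin oxidation of the remaining hydroxyl gives the tris(silyloxy)cyclobutanone F2, in which both flanking oxygens lie on the same face and both direct the ylide to the opposite one. Annulation with 12 and catalytic PMe3 on this single ketone gives the mono-spiro butenolide triethylsilyl ether F3. Selective removal of the triethylsilyl group (PPTS, MeOH) gives the mono-spiro butenolide alcohol F4. Dess–Martin oxidation then gives 15, now isolated, and a separate annulation with 14 comes back to the route at 16.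

Step 12. The second displacement may stall, because the remaining triflate sits next to a quaternary spiro carbon and is deactivated by the new vicinal bromide. The cis bromo-triflate intermediate has a hydrogen anti to the triflate and may eliminate. Ionisation with shift of the spiro vinyl carbon is also conceivable. The fallback replaces the vicinal bis(triflate) by activation of one oxygen at a time and sets out from diol 17. One equivalent of Tf2O gives the pair of mono-triflates, the 12-triflate F5 and the 11-triflate F6. Bromide (Bu4NBr) displaces each with inversion next to a free hydroxyl, which is far less deactivating than a triflate and cannot close an epoxide once the bromide is cis to it. This gives the 12-bromo-11-ol F7 and the 11-bromo-12-ol F8. Triflation gives the 12-bromo-11-triflate F9 and the 11-bromo-12-triflate F10, and a second displacement with Bu4NBr converges on 19, where the fallback rejoins the route.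

Step 13. Bromine may react by a radical path at the allylic, acetoxy-bearing side-chain carbon instead of adding to the alkene. The dehydrobromination needs a syn-periplanar E2 and may instead take the side-chain hydrogen to give an enol acetate. The amidine may also attack the β-bromo butenolide. The fallback builds the syn elimination into the reagent and sets out from 19. Anti-addition of PhSeBr (CH2Cl2, −20 °C → rt) should place selenium on C3 and C9 and bromine on C4 and C10, giving the bis(phenylselenide) adduct F11. Oxidation with H2O2 (pyridine, CH2Cl2, 0 °C) gives the bis(selenoxide) F12. The anti addition has left the ring hydrogen cis to selenium, and selenoxide elimination toward an oxygen-bearing carbon is disfavoured, so F12 should lose PhSeOH across C3–C4 and C9–C10 and return to the route at 21.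

Further compounds
F1 | step 9 | mono(triethylsilyl) ether of 4, silylated on the hydroxyl trans to its silyloxy neighbour | O[C@@H]1[C@H](O[Si](C)(C)C(C)(C)C)[C@@H](O[Si](C)(C)C(C)(C)C)[C@@H]1O[Si](CC)(CC)CC
F2 | step 9 | 2,3-bis(tert-butyldimethylsilyloxy)-4-(triethylsilyloxy)cyclobutan-1-one, the two silyloxy groups flanking the ketone on the same face | O=C1[C@H](O[Si](C)(C)C(C)(C)C)[C@@H](O[Si](C)(C)C(C)(C)C)[C@@H]1O[Si](CC)(CC)CC
F3 | step 9 | mono-spiro butenolide triethylsilyl ether: 15 with the ketone replaced by a CH–OSiEt3 whose oxygen is cis to the lactone oxygen | CCC[C@H](OC(C)=O)C1=C[C@@]2(OC1=O)[C@H](O[Si](C)(C)C(C)(C)C)[C@@H](O[Si](C)(C)C(C)(C)C)[C@@H]2O[Si](CC)(CC)CC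
F4 | step 9 | mono-spiro butenolide alcohol: F3 without the triethylsilyl group | CCC[C@H](OC(C)=O)C1=C[C@@]2(OC1=O)[C@H](O[Si](C)(C)C(C)(C)C)[C@@H](O[Si](C)(C)C(C)(C)C)[C@@H]2O
F5 | step 12 | 12-triflate of diol 17 (11-OH free) | CCC[C@H](OC(C)=O)C1=C[C@@]2(OC1=O)[C@H](OS(=O)(=O)C(F)(F)F)[C@@H](O)[C@@]21OC(=O)C([C@@H](CCC)OC(C)=O)=C1
F6 | step 12 | 11-triflate of diol 17 (12-OH free) | CCC[C@H](OC(C)=O)C1=C[C@@]2(OC1=O)[C@H](O)[C@@H](OS(=O)(=O)C(F)(F)F)[C@@]21OC(=O)C([C@@H](CCC)OC(C)=O)=C1
F7 | step 12 | 12-bromo-11-ol (C12 inverted, bromine cis to the 11-hydroxyl) | CCC[C@H](OC(C)=O)C1=C[C@@]2(OC1=O)[C@@H](Br)[C@@H](O)[C@@]21OC(=O)C([C@@H](CCC)OC(C)=O)=C1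
F8 | step 12 | 11-bromo-12-ol (C11 inverted, bromine cis to the 12-hydroxyl) | CCC[C@H](OC(C)=O)C1=C[C@@]2(OC1=O)[C@H](O)[C@H](Br)[C@@]21OC(=O)C([C@@H](CCC)OC(C)=O)=C1
F9 | step 12 | 12-bromo-11-triflate | CCC[C@H](OC(C)=O)C1=C[C@@]2(OC1=O)[C@@H](Br)[C@@H](OS(=O)(=O)C(F)(F)F)[C@@]21OC(=O)C([C@@H](CCC)OC(C)=O)=C1
F10 | step 12 | 11-bromo-12-triflate | CCC[C@H](OC(C)=O)C1=C[C@@]2(OC1=O)[C@H](OS(=O)(=O)C(F)(F)F)[C@H](Br)[C@@]21OC(=O)C([C@@H](CCC)OC(C)=O)=C1
F11 | step 13 | bis(phenylselenide) adduct of 19: 3,9-bis(phenylselanyl)-4,10-dibromo lactones, selenium and bromine trans on each ring, new centres not assigned | CCC[C@H](OC(C)=O)C1([Se]c3ccccc3)C(Br)[C@@]2(OC1=O)[C@@H](Br)[C@H](Br)[C@@]21OC(=O)C([Se]c3ccccc3)([C@@H](CCC)OC(C)=O)C1Br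
F12 | step 13 | bis(selenoxide) of F11 | CCC[C@H](OC(C)=O)C1([Se](=O)c3ccccc3)C(Br)[C@@]2(OC1=O)[C@@H](Br)[C@H](Br)[C@@]21OC(=O)C([Se](=O)c3ccccc3)([C@@H](CCC)OC(C)=O)C1Br
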